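**Assumption:** the target has no stereocentre and is achiral, so there is no enantiomer to select; all compounds are drawn in the enol tautomer that matches the given SMILES.

**Retrosynthetic overview**
1. The methylene bridge is cut last: formaldehyde joins the ring A monomer (butanoylphloroglucinol) to the ring B monomer (propanoylfilicinic acid), as in the biogenetic one-carbon bridging.
2. Ring A comes from a C6→C1 Claisen cyclisation of the linear tetraketide methyl 3,5,7-trioxodecanoate, released in the flask from a pyrone-masked tetraketide (triacetic acid lactone plus a butanoate unit).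
3. Ring B comes from the same C6→C1 Claisen mode, run on a tetraketide that already carries the gem-dimethyl group (methyl 2,2-dimethyl-3,5,7-trioxononanoate). It is assembled and cyclised in one flask from hexane-2,4-dione dianion and dimethyl dimethylmalonate, so the dearomatised ring forms directly and no later C-methylation is needed.
4. Order: ring A (steps 1–2), ring B (step 3), bridging (step 4).

**Route**

Step 1
Reactants: 1 4-hydroxy-6-methyl-2H-pyran-2-one (triacetic acid lactone); 2 methyl butanoate
Product: 3 4-hydroxy-6-(2-oxopentyl)-2H-pyran-2-one
Conditions: 1 (2.1 equiv), LiN(iPr)2 (commercial solution, 4.2 equiv), THF, −78 → −20 °C; 2 (1.0 equiv), −78 → 0 °C; 1 M HCl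
Reagents that add atoms: none
Why: the dilithio salt of 1 (O-4 and the 6-methyl carbon) is C-acylated at the methyl carbanion by the ester (Claisen-type ester condensation of a 1,3-dicarbonyl dianion, Hauser–Harris type), the second equivalent of dianion taking up the acidic proton of the product so that little free amide base is left to enolise 2; no stereocentre is formed.

Step 2
Reactants: 3 4-hydroxy-6-(2-oxopentyl)-2H-pyran-2-one
Product: 5 1-(2,4,6-trihydroxyphenyl)butan-1-one, via methyl 3,5,7-trioxodecanoate 4 (not isolated)
Conditions: Mg(OMe)2 (commercial solution in MeOH, 4 equiv), MeOH, reflux, 12 h; 1 M HCl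
Reagents that add atoms: none
Why: methoxide opens the lactone to the magnesium-chelated tetraketide ester 4, whose C-6 carbanion closes onto the C-1 ester (intramolecular Claisen/Dieckmann condensation, the phloroglucinol-forming mode of polyketide cyclisation, known for pyrone-masked triketo esters), magnesium chelation favouring this over the C2→C7 aldol, and the resulting triketone enolises to the aromatic ring; no stereocentre is formed.

Step 3
Reactants: 6 hexane-2,4-dione; 7 dimethyl 2,2-dimethylpropanedioate
Product: 9 3,5-dihydroxy-4,4-dimethyl-2-propanoylcyclohexa-2,5-dien-1-one, via methyl 2,2-dimethyl-3,5,7-trioxononanoate 8 (not isolated)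
Conditions: 6 (2.1 equiv), LiN(iPr)2 (commercial solution, 4.2 equiv), THF, −78 → 0 °C; 7 (1.0 equiv), −78 → 23 °C, then reflux, 6 h; 1 M HCl
Reagents that add atoms: none
Why: Proposed new method: the C-1 carbanion of dilithio hexane-2,4-dione (kinetic deprotonation at the methyl, not the ethyl CH2) acylates one ester of the non-enolisable diester 7 to give tetraketide 8 as its dianion, whose C-6 carbon then closes onto the remaining ester (6-exo C6→C1 Claisen, helped by the gem-dimethyl effect and driven by formation of the strongly stabilised triketone enolate), while the quaternary C-2 blocks the C2→C7 aldol and any aromatisation; the closest known reactions are the acylation of β-diketone dianions with esters to 1,3,5-triketones and the base-mediated Claisen (Dieckmann-type) cyclisation of 3,5,7-triketo esters to acylphloroglucinols; no stereocentre is formed.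

Step 4
Reactants: 9 3,5-dihydroxy-4,4-dimethyl-2-propanoylcyclohexa-2,5-dien-1-one; 5 1-(2,4,6-trihydroxyphenyl)butan-1-one
Product: 11 2-[(3-butanoyl-2,4,6-trihydroxyphenyl)methyl]-3,5-dihydroxy-4,4-dimethyl-6-propanoylcyclohexa-2,5-dien-1-one, via 5-hydroxy-6,6-dimethyl-2-methylidene-4-propanoylcyclohex-4-ene-1,3-dione 10 (not isolated)
Conditions: 9 (1.0 equiv), 5 (3.0 equiv), 1% aq. NaOH, N2, 0 °C; 37% aq. CH2O (1.0 equiv) added over 2 h, then 23 °C, 1 h; 1 M HCl; chromatography (excess 5 recovered)
Reagents that add atoms: formaldehyde, C=O
Why: hydroxymethylation and dehydration at the only free ring carbon of 9 (Knoevenagel type) gives the quinone-methide-like enetrione 10, which is captured by the phloroglucinolate of 5 at one of its two equivalent free ring carbons (Friedel–Crafts-type Michael addition, the classical alkaline formaldehyde bridging of acylphloroglucinols), excess 5 suppressing the ring B homodimer and double bridging; no stereocentre is formed.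

**Compound list**
1 | 4-hydroxy-6-methyl-2H-pyran-2-one (triacetic acid lactone) | CC1=CC(O)=CC(=O)O1 | starting material
2 | methyl butanoate | CCCC(=O)OC | starting material
3 | 4-hydroxy-6-(2-oxopentyl)-2H-pyran-2-one | CCCC(=O)CC1=CC(O)=CC(=O)O1 | intermediate
4 | methyl 3,5,7-trioxodecanoate (not isolated) | CCCC(=O)CC(=O)CC(=O)CC(=O)OC | intermediate
5 | 1-(2,4,6-trihydroxyphenyl)butan-1-one (butanoylphloroglucinol) | CCCC(=O)c1c(O)cc(O)cc1O | intermediate
6 | hexane-2,4-dione | CCC(=O)CC(C)=O | starting material
7 | dimethyl 2,2-dimethylpropanedioate (dimethyl dimethylmalonate) | COC(=O)C(C)(C)C(=O)OC | starting material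
8 | methyl 2,2-dimethyl-3,5,7-trioxononanoate (not isolated) | CCC(=O)CC(=O)CC(=O)C(C)(C)C(=O)OC | intermediate
9 | 3,5-dihydroxy-4,4-dimethyl-2-propanoylcyclohexa-2,5-dien-1-one (propanoylfilicinic acid) | CCC(=O)C1=C(O)C(C)(C)C(O)=CC1=O | intermediate
10 | 5-hydroxy-6,6-dimethyl-2-methylidene-4-propanoylcyclohex-4-ene-1,3-dione (not isolated) | CCC(=O)C1=C(O)C(C)(C)C(=O)C(=C)C1=O | intermediate
11 | 2-[(3-butanoyl-2,4,6-trihydroxyphenyl)methyl]-3,5-dihydroxy-4,4-dimethyl-6-propanoylcyclohexa-2,5-dien-1-one | CCCC(=O)c1c(O)cc(O)c(CC2=C(O)C(C)(C)C(O)=C(C(=O)CC)C2=O)c1O | target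

**Summary**
Total step count: 4. Longest linear sequence: 3 steps (1 → 3 → 5 → 11); step 3 is a one-step convergent branch.

**Steps most likely to fail, with fallbacks**

Step 3 (one-flask acylation and Claisen closure to ring B). The risks are partial dianion formation at the ethyl CH2 of 6 and slow closure onto the hindered ester. The fallback sets out from compound 1 and comes back at compound 9, building ring B in the biogenetic order with methylation after cyclisation. The dianion of 1 is acylated with methyl propanoate (LiN(iPr)2, THF) to give 4-hydroxy-6-(2-oxobutyl)-2H-pyran-2-one F1. Mg(OMe)2 in refluxing MeOH opens F1 to methyl 3,5,7-trioxononanoate F2, which closes in the flask by C6→C1 Claisen condensation to 1-(2,4,6-trihydroxyphenyl)propan-1-one F3. Geminal C-methylation of F3 with MeI (2.2 equiv) and NaOMe in MeOH dearomatises one ring carbon and gives 9, which is separated from the mono- and tri-methylated by-products.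

Step 4 (hetero-selective methylene bridging). The risks are homodimers, double bridging on ring A, and partner exchange of the bridged dimers in alkali. The fallback sets out from compound 9 and comes back at compound 11, fixing the one-carbon unit on ring B before ring A is present. Compound 9 reacts with bis(dimethylamino)methane (CH2Cl2, 0 °C) to give the Mannich base 2-[(dimethylamino)methyl]-3,5-dihydroxy-4,4-dimethyl-6-propanoylcyclohexa-2,5-dien-1-one F4, isolated as its zwitterion. Heating F4 with 5 (2 equiv) in dioxane at 80 °C expels dimethylamine and releases 10 slowly, with no free 9 present. Compound 10 is trapped by 5 to give 11.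

Step 2 (Claisen versus aldol closure of the tetraketide). The risks are closure to a resorcylate or incomplete lactone opening. The fallback sets out from compound 1 and comes back at compound 5, closing the ring at the triketide stage where no aldol mode exists and adding the acyl group afterwards. Mg(OMe)2 in refluxing MeOH opens 1 to methyl 3,5-dioxohexanoate F5. NaOMe at about 185 °C closes F5 by C6→C1 Claisen condensation to benzene-1,3,5-triol F6. Friedel–Crafts C-acylation of F6 with butanoyl chloride and AlCl3 (nitrobenzene–CH2Cl2) gives 5.

**Further compounds**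
F1 | step 3 | 4-hydroxy-6-(2-oxobutyl)-2H-pyran-2-one | CCC(=O)CC1=CC(O)=CC(=O)O1
F2 | step 3 | methyl 3,5,7-trioxononanoate | CCC(=O)CC(=O)CC(=O)CC(=O)OC
F3 | step 3 | 1-(2,4,6-trihydroxyphenyl)propan-1-one | CCC(=O)c1c(O)cc(O)cc1O
F4 | step 4 | 2-[(dimethylamino)methyl]-3,5-dihydroxy-4,4-dimethyl-6-propanoylcyclohexa-2,5-dien-1-one | CCC(=O)C1=C(O)C(C)(C)C(O)=C(CN(C)C)C1=O
F5 | step 2 | methyl 3,5-dioxohexanoate | COC(=O)CC(=O)CC(C)=O
F6 | step 2 | benzene-1,3,5-triol | Oc1cc(O)cc(O)c1
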